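A small charge of reagent goes with an early stop in the north-west run. In the north-west run, with 0.051 M of reagent, the starting material stands still at 58 %, while in the east run, with 0.31 M of reagent and the same catalyst, it falls to 1 %.

| flask | starting material | second substrate | reagent | free catalyst | remark | time |
|---|---|---|---|---|---|---|
| north-west | 0.10 M | 0.10 M | 0.051 M | 20 mM | run made earlier |  |
| east | 0.10 M | 0.10 M | 0.31 M | 20 mM | run made earlier |  |
| ochre | 0.10 M | 0.100 M | 0.100 M | 20 mM |  | 20 d |
| violet | 0.10 M | 0.100 M | 0.200 M | 20 mM |  | 20 d |
| red | 0.10 M | 0.100 M | 0.400 M | 20 mM |  | 20 d |

| run | time / d | target / % | starting material / % |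
|---|---|---|---|
| north-west | 1.04 | 9 | 79 |
| north-west | 3.00 | 15 | 64 |
| north-west | 6.00 | 20 | 57 |
| north-west | 8.00 | 23 | 56 |
| north-west | 12.0 | 18 | 61 |
| north-west | 15.0 | 17 | 59 |
| north-west | 20.0 | 18 | 58 |
| east | 1.67 | 37 | 21 |
| east | 2.50 | 41 | 12 |
| east | 4.00 | 46 | 2 |
| east | 6.00 | 50 | 2 |
| east | 8.00 | 47 | 3 |
| east | 12.0 | 48 | 1 |
| east | 20.0 | 47 | 1 |

(standard deviation of a reading: 2 percentage points)

- the numbers in the tables scatter by 2 percentage points (one standard deviation)
- "hardly changes" means that all values lie within two and a half points (for a concentration: within two and a half percent of the largest)

* amount of target at the end, in percent of the starting material charged for ochre, violet, red, in this order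
* how the row runs (falls all the way / falls, then rises / hardly changes / rises all the way / rises, then falls)

I take reagent as the limiting reagent of the north-west run, and I read the stop as its whole charge of 0.051 M consumed. So 0.051 M of reagent paid for 0.0420 M of starting material lost, a price of 1.21 reagent per starting material. Ochre then has 0.824 of what I call the cover, [reagent] charged over price times [starting material] charged. Violet has 1.65 and red 3.29. On this reading, a cover below 1 gives the fraction of starting material lost, and above 1 the starting material ends first.

The east run tests this: its cover is 2.55, and 1 % of its starting material remains, as the reading says. But the cover tells how much is lost, not what it becomes. For that I have two readings of target per starting material lost, 0.429 in the north-west run and 0.475 in the east run, equal within the scatter. I take their mean, 0.452, though two runs are a thin base. My reckoning gives 37.2 % for ochre and 45.2 % for violet and for red, a rise and then a flat row.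

The forecast says 33 %, 44 %, 47 %, rises all the way, in its words “The row rises, then flattens towards the ceiling”.

The flasks give 42.5 %, 57.4 % and 43.7 %, so the row rises, then falls.

    starting material + reagent → uncatalysed product (k = 0.0922 /M/h)
    second substrate + free catalyst ⇌ catalyst intermediate B (K = 133 /M, k = 2.35 /M/h)
    reagent + catalyst intermediate B → free catalyst + second product (k = 0.890 /M/h)
    2 second substrate → self-condensation product (k = 0.384 /M/h)
    reagent + catalyst intermediate A → free catalyst + target (k = 2.15 /M/h)
    starting material + free catalyst ⇌ catalyst intermediate A (K = 14.0 /M, k = 1.88 /M/h)

The cover parts ochre from violet: ochre, at 0.824, ends with 0.039 % of its reagent and 26 % of its starting material, while violet, at 1.65, ends with 27 % of its reagent and 0 % of its starting material. The row turns at 0.15 M of reagent, a cover of 1.26. Red ends lower than violet, and the main reason for what red lacks is the loss of starting material with reagent to uncatalysed product: with that step taken away, red ends at >99.9 % of target instead of 43.7 %.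

(The data were computed with made-up constants.)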